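**Plan**
- Retrosynthetic cuts, in order: the CO2H carbon back to a C3 allyl group (C=C cleavage); ring bond C3–O2 (hydroperoxide displacing a C3 mesylate); C6–O1 plus a temporary C1′–OH back to a C1′–C6 epoxide, i.e. a (Z)-alkene C1′=C6; finally C1′–C2′, between an alkenyl carbon and a boron-bearing stereocentre.
- Enabling feature: C1′ is the exocyclic CH2 on the quaternary peroxy carbon C6 of the 1,2-dioxane ring, so it can be carried as the sp2 CH of a C1′=C6 alkene whose C6 end later takes O1. C2′ is a plain CH(CH3) centre that can sit on boron. Two nucleophilic carbons (alkenyl-Li and alkyl-B) are joined on one boron and released by I2.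
- Forward order: boronic ester 5 and alkenyl iodide 10 are made separately and joined by a Zweifel coupling; then C3 carbinol/allyl, mesylate, epoxide, hydroperoxide; the only ring (the 1,2-dioxane) closes by 6-exo-tet peroxide alkylation; C1′ is deoxygenated and the allyl group is cleaved to the acid.
- Stereochemistry: C2′ from sparteine-controlled lithiation–borylation, carried through the coupling with retention; C4 from (R)-3-bromo-2-methylpropan-1-ol; C3 from Brown allylboration followed by SN2 inversion; C6 from Shi epoxidation followed by invertive perhydrolysis.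

Key step: step 6

Remark (locants): the ring is numbered O1–O2–C3–C4–C5–C6 as in the target (C3 bears the two-carbon arm, C4 and C6 one methyl each); the C6 side chain runs from C1′ (CH2) to C11′ (CH2Ph), with C2′ the CH(CH3) centre.
Remark (assumption): 10-phenyldecan-1-ol, (R)-3-bromo-2-methylpropan-1-ol, (+)-sparteine, MeBpin, (+)-Ipc2B(allyl) and the L-fructose-derived Shi ketone are taken as purchasable.

**Route**

Step 1
Reactants: 1 10-phenyldecan-1-ol
Product: 2 10-phenyldecyl N,N-diisopropylcarbamate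
Conditions: iPr2NC(O)Cl, Et3N, CH2Cl2, reflux
Reagents that add atoms: N,N-diisopropylcarbamoyl chloride, CC(C)N(C(C)C)C(Cl)=O
Why: O-carbamoylation of a primary alcohol installs the directing and leaving group needed for the sparteine-mediated lithiation; no stereocentre is involved.

Step 2
Reactants: 2 10-phenyldecyl N,N-diisopropylcarbamate
Product: 5 2-[(2R)-11-phenylundecan-2-yl]-4,4,5,5-tetramethyl-1,3,2-dioxaborolane, via lithio carbamate 3 (not isolated), via boronate complex 4 (not isolated)
Conditions: sBuLi, (+)-sparteine, Et2O, −78 °C; MeBpin, −78 °C; MgBr2·OEt2, then reflux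
Reagents that add atoms: methylboronic acid pinacol ester (MeBpin), CB1OC(C)(C)C(C)(C)O1
Why: Lithiation–borylation (Hoppe-type carbamate lithiation, then 1,2-metallate rearrangement): sBuLi/(+)-sparteine removes the pro-R hydrogen to give the configurationally stable (R)-lithio carbamate, MeBpin is captured with retention, and the MgBr2-promoted shift of methyl expels the carbamate with inversion, which sets C2′ as R.

Step 3
Reactants: 6 (R)-3-bromo-2-methylpropan-1-ol
Product: 7 (R)-(3-bromo-2-methylpropoxy)(tert-butyl)dimethylsilane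
Conditions: TBSCl, imidazole, CH2Cl2, 0 °C to rt
Reagents that add atoms: tert-butyldimethylsilyl chloride, CC(C)(C)[Si](C)(C)Cl
Why: Standard silylation protects the primary alcohol against the organometallic steps that follow; the C4 centre comes unchanged from the chiral pool.

Step 4
Reactants: 7 (R)-(3-bromo-2-methylpropoxy)(tert-butyl)dimethylsilane
Product: 8 (S)-tert-butyldimethyl[(2-methylpent-4-yn-1-yl)oxy]silane
Conditions: LiC≡CH·H2NCH2CH2NH2, DMSO, 0 °C to rt
Reagents that add atoms: lithium acetylide–ethylenediamine complex, [Li]C#C.NCCN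
Why: SN2 alkylation of acetylide by the primary bromide adds the two alkyne carbons; the stereocentre is not touched (the descriptor becomes S only through the priority change).

Step 5
Reactants: 8 (S)-tert-butyldimethyl[(2-methylpent-4-yn-1-yl)oxy]silane
Product: 10 tert-butyl{[(2S,4E)-5-iodo-2,4-dimethylpent-4-en-1-yl]oxy}dimethylsilane, via alkenylalane 9 (not isolated)
Conditions: Me3Al, Cp2ZrCl2 (0.2 equiv), CH2Cl2, 0 °C to rt; then I2, THF, −30 to 0 °C
Reagents that add atoms: trimethylaluminium, C[Al](C)C; iodine, II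
Why: Negishi zirconium-catalysed carboalumination adds methyl and aluminium syn across the terminal alkyne (methyl to the internal carbon), and iodinolysis with retention gives the (E)-alkenyl iodide that carries C6 with its methyl and C1′.

Step 6
Reactants: 10 tert-butyl{[(2S,4E)-5-iodo-2,4-dimethylpent-4-en-1-yl]oxy}dimethylsilane; 5 2-[(2R)-11-phenylundecan-2-yl]-4,4,5,5-tetramethyl-1,3,2-dioxaborolane
Product: 14 tert-butyldimethyl{[(2S,4Z,6R)-2,4,6-trimethyl-15-phenylpentadec-4-en-1-yl]oxy}silane, via alkenyllithium 11 (not isolated), via boronate complex 12 (not isolated), via iodo boronic ester 13 (not isolated)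
Conditions: 10, tBuLi (2 equiv), Et2O, −78 °C; 5 in THF, −78 °C; I2 in THF, −78 °C; NaOMe, MeOH, −78 °C to rt
Reagents that add atoms: none
Why: Zweifel olefination: iodine–lithium exchange gives alkenyllithium 11, which adds to the empty boron orbital of 5 to give ate complex 12, so that two nucleophilic carbons sit on one boron; I2 then attacks the electron-rich alkene of 12 and drives a 1,2-shift of the secondary alkyl group from boron to C1′ anti to the iodonium (13), and NaOMe triggers anti elimination of boron and iodine. The closest known reaction type is the Zweifel coupling of enantioenriched secondary pinacol boronic esters with alkenyllithiums. No ring is closed. No stereocentre is created: C2′ migrates with retention because the new C–C bond forms on the face that the C–B bond occupied, so the R configuration from step 2 is carried over, and the anti-shift/anti-elimination sequence converts the (E)-alkenyl metal into the (Z)-alkene (C2′ cis to C5). The step needs migration of the alkyl carbon only, which is secured because it is the sole carbon ligand on boron besides the alkenyl group, and iodination of the ate-complex alkene only, which is far more electron-rich than the phenyl ring. The silyl ether is inert to tBuLi at −78 °C and to I2/NaOMe.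

Step 7
Reactants: 14 tert-butyldimethyl{[(2S,4Z,6R)-2,4,6-trimethyl-15-phenylpentadec-4-en-1-yl]oxy}silane
Product: 15 (2S,4Z,6R)-2,4,6-trimethyl-15-phenylpentadec-4-en-1-ol
Conditions: Bu4NF, THF, 0 °C to rt
Reagents that add atoms: none
Why: Fluoride desilylation frees the primary alcohol (the future C3) without touching the alkene or either stereocentre.

Step 8
Reactants: 15 (2S,4Z,6R)-2,4,6-trimethyl-15-phenylpentadec-4-en-1-ol
Product: 18 (4R,5S,7Z,9R)-5,7,9-trimethyl-18-phenyloctadeca-1,7-dien-4-ol, via aldehyde 16 (not isolated), via borinate 17 (not isolated)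
Conditions: Dess–Martin periodinane, CH2Cl2, rt; crude aldehyde, (+)-Ipc2B(allyl), Et2O, −78 °C; NaOH, H2O2, 0 °C to rt
Reagents that add atoms: (+)-B-allyldiisopinocampheylborane, C=CCB([C@H]1C[C@H]2C[C@@H]([C@@H]1C)C2(C)C)[C@H]1C[C@H]2C[C@@H]([C@@H]1C)C2(C)C
Why: Dess–Martin oxidation followed by Brown allylboration: the crude α-methyl aldehyde reacts through a chair Zimmerman–Traxler transition state in which the reagent derived from (−)-α-pinene delivers allyl to the Re face, which sets C3 as the (R)-carbinol (anti to the C4 methyl) under reagent control against the weak Felkin bias, and the allyl group is the masked acetic acid arm.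

Step 9
Reactants: 18 (4R,5S,7Z,9R)-5,7,9-trimethyl-18-phenyloctadeca-1,7-dien-4-ol
Product: 19 (4R,5S,7Z,9R)-5,7,9-trimethyl-18-phenyloctadeca-1,7-dien-4-yl methanesulfonate
Conditions: MsCl, Et3N, CH2Cl2, 0 °C
Reagents that add atoms: methanesulfonyl chloride, CS(Cl)(=O)=O
Why: Mesylation with retention turns the C3 oxygen into the leaving group for the later ring closure and, at the same time, stops this hydroxyl from opening the epoxide to a tetrahydrofuran.

Step 10
Reactants: 19 (4R,5S,7Z,9R)-5,7,9-trimethyl-18-phenyloctadeca-1,7-dien-4-yl methanesulfonate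
Product: 20 (4R,5S)-5-methyl-6-{(2R,3S)-2-methyl-3-[(2R)-11-phenylundecan-2-yl]oxiran-2-yl}hex-1-en-4-yl methanesulfonate
Conditions: L-fructose-derived Shi ketone (0.3 equiv), KHSO5 (as 2KHSO5·KHSO4·K2SO4), K2CO3, Bu4NHSO4, MeCN/CH2(OMe)2/aq. Na2B4O7 buffer pH 10.5, 0 °C
Reagents that add atoms: potassium peroxymonosulfate, [K+].[O-]S(=O)(=O)OO
Why: Shi epoxidation: the chiral dioxirane formed from the ketone attacks only the electron-rich trisubstituted alkene through a spiro transition state (the terminal alkene is untouched), and the L-fructose-derived catalyst places oxygen on the face that gives the (2R,3S)-oxirane, the configuration from which C6 is derived.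

Step 11
Reactants: 20 (4R,5S)-5-methyl-6-{(2R,3S)-2-methyl-3-[(2R)-11-phenylundecan-2-yl]oxiran-2-yl}hex-1-en-4-yl methanesulfonate
Product: 21 (4R,5S,7S,8S,9R)-7-hydroperoxy-8-hydroxy-5,7,9-trimethyl-18-phenyloctadec-1-en-4-yl methanesulfonate
Conditions: H2O2 (anhydrous, in Et2O), H3PMo12O40 (cat.), Et2O, rt
Reagents that add atoms: hydrogen peroxide, OO
Why: Acid-catalysed perhydrolysis of a trisubstituted epoxide: H2O2 attacks the more substituted carbon C6 from the back (borderline SN2, inversion), so the tertiary hydroperoxide has the C6 configuration of the target and the oxirane oxygen stays as the temporary C1′ hydroxyl; mesylate and terminal alkene are inert.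

Step 12
Reactants: 21 (4R,5S,7S,8S,9R)-7-hydroperoxy-8-hydroxy-5,7,9-trimethyl-18-phenyloctadec-1-en-4-yl methanesulfonate
Product: 22 (1S,2R)-1-[(3S,4S,6S)-4,6-dimethyl-3-(prop-2-en-1-yl)-1,2-dioxan-6-yl]-2-methyl-11-phenylundecan-1-ol
Conditions: KOtBu (1.0 equiv), 18-crown-6, THF, 0 °C
Reagents that add atoms: none
Why: Intramolecular alkylation of a hydroperoxide: one equivalent of base ionises only the OOH (far more acidic than the alcohol), and the peroxy anion displaces the secondary mesylate 6-exo-tet with inversion, which closes the 1,2-dioxane and sets C3 as S with its carbon arm cis to the C4 methyl.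

Step 13
Reactants: 22 (1S,2R)-1-[(3S,4S,6S)-4,6-dimethyl-3-(prop-2-en-1-yl)-1,2-dioxan-6-yl]-2-methyl-11-phenylundecan-1-ol
Product: 23 O-{(1S,2R)-1-[(3S,4S,6S)-4,6-dimethyl-3-(prop-2-en-1-yl)-1,2-dioxan-6-yl]-2-methyl-11-phenylundecyl} O-phenyl carbonothioate
Conditions: PhOC(S)Cl, pyridine, DMAP (cat.), CH2Cl2, rt
Reagents that add atoms: O-phenyl chlorothionoformate, S=C(Cl)Oc1ccccc1
Why: Acylation of the remaining secondary alcohol as its phenyl thionocarbonate under neutral conditions prepares it for radical removal; the dialkyl peroxide tolerates the reagent.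

Step 14
Reactants: 23 O-{(1S,2R)-1-[(3S,4S,6S)-4,6-dimethyl-3-(prop-2-en-1-yl)-1,2-dioxan-6-yl]-2-methyl-11-phenylundecyl} O-phenyl carbonothioate
Product: 24 (3S,4S,6R)-4,6-dimethyl-6-[(2R)-2-methyl-11-phenylundecyl]-3-(prop-2-en-1-yl)-1,2-dioxane
Conditions: Bu3SnH (5 equiv, about 1 M), Et3B, air, toluene, 0 °C
Reagents that add atoms: none
Why: Barton–McCombie deoxygenation turns C1′ into the CH2 of the target; a concentrated, fast hydrogen donor at low temperature should trap the C1′ radical before it attacks the neighbouring O–O bond, as in tin hydride reductions of β-halo peroxides, and the C6 descriptor changes to R only through the priority change.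

Step 15
Reactants: 24 (3S,4S,6R)-4,6-dimethyl-6-[(2R)-2-methyl-11-phenylundecyl]-3-(prop-2-en-1-yl)-1,2-dioxane
Product: 26 2-{(3S,4S,6R)-4,6-dimethyl-6-[(2R)-2-methyl-11-phenylundecyl]-1,2-dioxan-3-yl}acetic acid, via aldehyde 25 (not isolated)
Conditions: O3, pyridine, CH2Cl2, −78 °C; then NaClO2, NaH2PO4, 2-methylbut-2-ene, tBuOH/H2O, 0 °C to rt
Reagents that add atoms: ozone, [O-][O+]=O; sodium chlorite, [Na+].[O-]Cl=O
Why: Pyridine-mediated reductive ozonolysis cleaves the terminal alkene directly to the aldehyde without a reducing agent that could touch the O–O bond, and Pinnick oxidation under buffered, weakly acidic conditions gives the acid without base-induced opening of the β-peroxy carbonyl system.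

**Compound list**
1 | 10-phenyldecan-1-ol | OCCCCCCCCCCc1ccccc1 | starting material
2 | 10-phenyldecyl N,N-diisopropylcarbamate | CC(C)N(C(C)C)C(=O)OCCCCCCCCCCc1ccccc1 | intermediate
3 | (R)-1-(diisopropylcarbamoyloxy)-10-phenyldecyllithium, (+)-sparteine complex (ligand not drawn) | [Li][C@@H](OC(=O)N(C(C)C)C(C)C)CCCCCCCCCc1ccccc1 | intermediate
4 | lithium [(1R)-1-(diisopropylcarbamoyloxy)-10-phenyldecyl](methyl)(pinacolato)borate | [Li+].C[B-]1(OC(C)(C)C(C)(C)O1)[C@@H](OC(=O)N(C(C)C)C(C)C)CCCCCCCCCc1ccccc1 | intermediate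
5 | 2-[(2R)-11-phenylundecan-2-yl]-4,4,5,5-tetramethyl-1,3,2-dioxaborolane | C[C@H](CCCCCCCCCc1ccccc1)B1OC(C)(C)C(C)(C)O1 | intermediate
6 | (R)-3-bromo-2-methylpropan-1-ol | BrC[C@H](C)CO | starting material
7 | (R)-(3-bromo-2-methylpropoxy)(tert-butyl)dimethylsilane | BrC[C@H](C)CO[Si](C)(C)C(C)(C)C | intermediate
8 | (S)-tert-butyldimethyl[(2-methylpent-4-yn-1-yl)oxy]silane | C#CC[C@H](C)CO[Si](C)(C)C(C)(C)C | intermediate
9 | {(1E,4S)-5-[(tert-butyldimethylsilyl)oxy]-2,4-dimethylpent-1-en-1-yl}dimethylalane | C[Al](C)/C=C(C)/C[C@H](C)CO[Si](C)(C)C(C)(C)C | intermediate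
10 | tert-butyl{[(2S,4E)-5-iodo-2,4-dimethylpent-4-en-1-yl]oxy}dimethylsilane | I/C=C(C)/C[C@H](C)CO[Si](C)(C)C(C)(C)C | intermediate
11 | {(1E,4S)-5-[(tert-butyldimethylsilyl)oxy]-2,4-dimethylpent-1-en-1-yl}lithium | [Li]/C=C(C)/C[C@H](C)CO[Si](C)(C)C(C)(C)C | intermediate
12 | lithium {(1E,4S)-5-[(tert-butyldimethylsilyl)oxy]-2,4-dimethylpent-1-en-1-yl}[(2R)-11-phenylundecan-2-yl](pinacolato)borate | [Li+].C[C@H](CCCCCCCCCc1ccccc1)[B-]1(OC(C)(C)C(C)(C)O1)/C=C(C)/C[C@H](C)CO[Si](C)(C)C(C)(C)C | intermediate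
13 | 2-{(4S)-5-[(tert-butyldimethylsilyl)oxy]-2-iodo-2,4-dimethyl-1-[(2R)-11-phenylundecan-2-yl]pentyl}-4,4,5,5-tetramethyl-1,3,2-dioxaborolane (anti adduct; forms as two diastereomers from the two alkene faces, one drawn, both give 14) | C[C@H](CCCCCCCCCc1ccccc1)[C@H](B1OC(C)(C)C(C)(C)O1)[C@@](C)(I)C[C@H](C)CO[Si](C)(C)C(C)(C)C | intermediate
14 | tert-butyldimethyl{[(2S,4Z,6R)-2,4,6-trimethyl-15-phenylpentadec-4-en-1-yl]oxy}silane | C[C@H](CCCCCCCCCc1ccccc1)/C=C(C)\C[C@H](C)CO[Si](C)(C)C(C)(C)C | intermediate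
15 | (2S,4Z,6R)-2,4,6-trimethyl-15-phenylpentadec-4-en-1-ol | C[C@H](CCCCCCCCCc1ccccc1)/C=C(C)\C[C@H](C)CO | intermediate
16 | (2S,4Z,6R)-2,4,6-trimethyl-15-phenylpentadec-4-enal | C[C@H](CCCCCCCCCc1ccccc1)/C=C(C)\C[C@H](C)C=O | intermediate
17 | (4R,5S,7Z,9R)-5,7,9-trimethyl-18-phenyloctadeca-1,7-dien-4-yl diisopinocampheylborinate | C[C@H](CCCCCCCCCc1ccccc1)/C=C(C)\C[C@H](C)[C@@H](CC=C)OB([C@H]1C[C@H]2C[C@@H]([C@@H]1C)C2(C)C)[C@H]1C[C@H]2C[C@@H]([C@@H]1C)C2(C)C | intermediate
18 | (4R,5S,7Z,9R)-5,7,9-trimethyl-18-phenyloctadeca-1,7-dien-4-ol | C[C@H](CCCCCCCCCc1ccccc1)/C=C(C)\C[C@H](C)[C@@H](CC=C)O | intermediate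
19 | (4R,5S,7Z,9R)-5,7,9-trimethyl-18-phenyloctadeca-1,7-dien-4-yl methanesulfonate | C[C@H](CCCCCCCCCc1ccccc1)/C=C(C)\C[C@H](C)[C@@H](CC=C)OS(C)(=O)=O | intermediate
20 | (4R,5S)-5-methyl-6-{(2R,3S)-2-methyl-3-[(2R)-11-phenylundecan-2-yl]oxiran-2-yl}hex-1-en-4-yl methanesulfonate | C[C@H](CCCCCCCCCc1ccccc1)[C@@H]1O[C@]1(C)C[C@H](C)[C@@H](CC=C)OS(C)(=O)=O | intermediate
21 | (4R,5S,7S,8S,9R)-7-hydroperoxy-8-hydroxy-5,7,9-trimethyl-18-phenyloctadec-1-en-4-yl methanesulfonate | C[C@H](CCCCCCCCCc1ccccc1)[C@H](O)[C@@](C)(OO)C[C@H](C)[C@@H](CC=C)OS(C)(=O)=O | intermediate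
22 | (1S,2R)-1-[(3S,4S,6S)-4,6-dimethyl-3-(prop-2-en-1-yl)-1,2-dioxan-6-yl]-2-methyl-11-phenylundecan-1-ol | C[C@H](CCCCCCCCCc1ccccc1)[C@H](O)[C@]1(C)C[C@H](C)[C@H](CC=C)OO1 | intermediate
23 | O-{(1S,2R)-1-[(3S,4S,6S)-4,6-dimethyl-3-(prop-2-en-1-yl)-1,2-dioxan-6-yl]-2-methyl-11-phenylundecyl} O-phenyl carbonothioate | C[C@H](CCCCCCCCCc1ccccc1)[C@H](OC(=S)Oc2ccccc2)[C@]1(C)C[C@H](C)[C@H](CC=C)OO1 | intermediate
24 | (3S,4S,6R)-4,6-dimethyl-6-[(2R)-2-methyl-11-phenylundecyl]-3-(prop-2-en-1-yl)-1,2-dioxane | C[C@H](CCCCCCCCCc1ccccc1)C[C@]1(C)C[C@H](C)[C@H](CC=C)OO1 | intermediate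
25 | 2-{(3S,4S,6R)-4,6-dimethyl-6-[(2R)-2-methyl-11-phenylundecyl]-1,2-dioxan-3-yl}acetaldehyde | C[C@H](CCCCCCCCCc1ccccc1)C[C@]1(C)C[C@H](C)[C@H](CC=O)OO1 | intermediate
26 | 2-{(3S,4S,6R)-4,6-dimethyl-6-[(2R)-2-methyl-11-phenylundecyl]-1,2-dioxan-3-yl}acetic acid | C[C@H](CCCCCCCCCc1ccccc1)C[C@]1(C)C[C@H](C)[C@H](CC(=O)O)OO1 | target

**Count and risks**
Total step count: 15. Longest linear sequence: 13 steps (steps 3 to 15, from 6); the other branch (steps 1 and 2) joins at step 6.

Steps most likely to fail: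

1. Step 14. The C1′ radical sits next to the O–O bond and may attack O1 intramolecularly (homolytic substitution giving an oxirane and an opened ring) faster than it takes hydrogen, and stannyl radicals may also attack the peroxide. The fallback sets out from 19 and comes back at 24. It never places oxygen on C1′: Mukaiyama–Isayama hydroperoxysilylation of 19 with Co(thd)2 [bis(2,2,6,6-tetramethylheptane-3,5-dionato)cobalt], O2 and Et3SiH in ClCH2CH2Cl at rt delivers hydrogen to C1′ and the silylperoxy group to C6, stopped before the slower monosubstituted alkene reacts. This gives (4R,5S,9R)-5,7,9-trimethyl-18-phenyl-7-[(triethylsilyl)peroxy]octadec-1-en-4-yl methanesulfonate F1 as both C7 epimers. Bu4NF in THF at 0 °C then frees the peroxy anion, which displaces the mesylate (6-exo-tet, inversion at C3) to give 24 together with its C6 epimer (3S,4S,6S)-4,6-dimethyl-6-[(2R)-2-methyl-11-phenylundecyl]-3-(prop-2-en-1-yl)-1,2-dioxane F2, removed by chromatography. Control of C6 is given up in exchange for avoiding the radical deoxygenation.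

2. Step 11. The activated epoxide may ionise at C6 before the peroxide is captured (loss of configuration at C6), or undergo attack at C1′ or a 1,2-shift to a ketone. The fallback sets out from 20 and comes back at 22. The order of the two ring C–O bonds is reversed so that the tertiary carbon is attacked intramolecularly: the mesylate of 20 is displaced by 2-methoxyprop-2-yl hydroperoxide with CsOH·H2O in DMF at 0 °C (intermolecular SN2, inversion at C3) to give the peroxyketal (2R,3S)-2-{(2S,3S)-3-[(2-methoxypropan-2-yl)peroxy]-2-methylhex-5-en-1-yl}-2-methyl-3-[(2R)-11-phenylundecan-2-yl]oxirane F3. Pyridinium p-toluenesulfonate in MeOH removes the ketal to give the free hydroperoxide (2R,3S)-2-[(2S,3S)-3-hydroperoxy-2-methylhex-5-en-1-yl]-2-methyl-3-[(2R)-11-phenylundecan-2-yl]oxirane F4, and a trace of camphorsulfonic acid in CH2Cl2 lets it open the epoxide at C6 from the back (6-exo, inversion) to give 22.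

3. Step 2. Methyl is a poor migrating group, so the ate complex may revert or the lithio carbamate may decompose or lose configuration before the 1,2-shift. The fallback sets out from 2 and comes back at 5. The lithio carbamate 3 (sBuLi, (+)-sparteine, Et2O, −78 °C) is trapped with 2-isopropoxy-4,4,5,5-tetramethyl-1,3,2-dioxaborolane to give the isolable (1R)-10-phenyl-1-(4,4,5,5-tetramethyl-1,3,2-dioxaborolan-2-yl)decyl N,N-diisopropylcarbamate F5. MeMgBr in Et2O (−78 °C to reflux) then adds irreversibly at boron, and the magnesium cation assists loss of the carbamate as methyl shifts with inversion (Matteson-type sequence), giving 5.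

Further compounds
F1 | step 14 | (4R,5S,9R)-5,7,9-trimethyl-18-phenyl-7-[(triethylsilyl)peroxy]octadec-1-en-4-yl methanesulfonate (both C7 epimers) | C[C@H](CCCCCCCCCc1ccccc1)CC(C)(OO[Si](CC)(CC)CC)C[C@H](C)[C@@H](CC=C)OS(C)(=O)=O
F2 | step 14 | (3S,4S,6S)-4,6-dimethyl-6-[(2R)-2-methyl-11-phenylundecyl]-3-(prop-2-en-1-yl)-1,2-dioxane | C[C@H](CCCCCCCCCc1ccccc1)C[C@@]1(C)C[C@H](C)[C@H](CC=C)OO1
F3 | step 11 | (2R,3S)-2-{(2S,3S)-3-[(2-methoxypropan-2-yl)peroxy]-2-methylhex-5-en-1-yl}-2-methyl-3-[(2R)-11-phenylundecan-2-yl]oxirane | C[C@H](CCCCCCCCCc1ccccc1)[C@@H]1O[C@]1(C)C[C@H](C)[C@H](CC=C)OOC(C)(C)OC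
F4 | step 11 | (2R,3S)-2-[(2S,3S)-3-hydroperoxy-2-methylhex-5-en-1-yl]-2-methyl-3-[(2R)-11-phenylundecan-2-yl]oxirane | C[C@H](CCCCCCCCCc1ccccc1)[C@@H]1O[C@]1(C)C[C@H](C)[C@H](CC=C)OO
F5 | step 2 | (1R)-10-phenyl-1-(4,4,5,5-tetramethyl-1,3,2-dioxaborolan-2-yl)decyl N,N-diisopropylcarbamate | CC(C)N(C(C)C)C(=O)O[C@H](B1OC(C)(C)C(C)(C)O1)CCCCCCCCCc1ccccc1
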